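**Plan**
1. Numbering: ring C1 (quaternary carbinol), C2 (ketone), C3 (CH2), C4 (CHOH), C5 (CHOBz), C6 (CHOH); C7 is the exocyclic CH2OBz. Retrosynthesis: take off the acetonide and silyl groups, cut the ring at C2=C3, then remove the two outer alkene carbons, the benzoates and the C1–C7 bond, which leaves diacetone-D-mannose.
2. Enabling feature: in the six-membered carbocycle C1–C6, the C2 carbonyl with its C3 methylene is a hydrolysed ring enol ether C2(OSi)=C3. C1 is quaternary, so an open-chain C2 methyl ketone enolises only outwards, and a 2-silyloxyalkene on C1 and a vinyl group on C4 can be joined with loss of ethylene.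
3. Forward: mannose C1–C6 become C2, C1, C6, C5, C4, C3. Formaldehyde aldol adds C7; Wittig opening of the lactol; dibenzoylation; terminal acetonide to bis-silyl ether; Wacker oxidation to the C2 ketone; C3 aldehyde to vinyl; enol silylation; metathesis closes the only ring; two deprotections.
4. Stereochemistry: C6, C5 and C4 are C3, C4 and C5 of D-mannose. C1 is fixed in the aldol by re-closure to the cis-fused lactol. No stereocentre is formed or inverted afterwards.

Key step: step 11

Remark: lactol 3 is an anomeric mixture and is drawn without configuration at the anomeric carbon, which becomes sp2 carbon C2 in step 2.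
Assumption: commercial 2,3:5,6-di-O-isopropylidene-α-D-mannofuranose is taken as the chiral starting material.

**Route**

Step 1
Reactants: 1 2,3:5,6-di-O-isopropylidene-α-D-mannofuranose; 2 formaldehyde
Product: 3 2-C-(hydroxymethyl)-2,3:5,6-di-O-isopropylidene-D-mannofuranose (lactol; the new CH2OH is C7 on quaternary C1)
Conditions: 37% aq. HCHO (excess), K2CO3, MeOH, 65 °C
Reagents that add atoms: formaldehyde (2), C=O
Why: Crossed aldol (hydroxymethylation) of the aldehyde form of a 2,3-O-isopropylidene furanose with formaldehyde, a known reaction of this lactol class: the dioxolane enolate is attacked on the face away from the neighbouring C5 chain and only that adduct can re-close to the cis-fused lactol, so CH2OH replaces the hydrogen on C1 with retention and fixes the quaternary centre, while the lactol form protects the aldehyde from Cannizzaro reduction.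

Step 2
Reactants: 3 branched lactol
Product: 4 open-chain alkene diol: C2 vinyl on quaternary C1, free C7–OH and C5–OH, acetonides on O1/O6 and O4/O3 (1,2-dideoxy-3-C-(hydroxymethyl)-3,4:6,7-di-O-isopropylidene-D-manno-hept-1-enitol)
Conditions: Ph3PCH3Br, n-BuLi, THF, −20 °C → rt
Reagents that add atoms: methyltriphenylphosphonium bromide, C[P+](c1ccccc1)(c1ccccc1)c1ccccc1.[Br-]
Why: Wittig methylenation of a lactol through its hydroxy aldehyde tautomer; C1 carries no hydrogen and cannot epimerise, and turning C2 into a vinyl group frees O5 for acylation while postponing the C2 carbonyl, which with a free C5 hydroxyl would close to a hemiketal.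

Step 3
Reactants: 4 alkene diol; 5 benzoyl chloride
Product: 6 dibenzoate of 4 (C7–OBz and C5–OBz; both acetonides and the C2 vinyl group retained)
Conditions: BzCl, pyridine, DMAP (cat.), CH2Cl2, 0 °C → rt
Reagents that add atoms: benzoyl chloride (5), O=C(Cl)c1ccccc1
Why: DMAP-catalysed acylation of the only two free hydroxyl groups, the primary C7–OH and the secondary C5–OH, installs both benzoates of the target at once.

Step 4
Reactants: 6 dibenzoate
Product: 7 terminal diol (C4–OH and C3–OH free; C1/C6 acetonide, C2 vinyl, C5 and C7 benzoates retained)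
Conditions: AcOH/H2O (4:1), 35 °C
Reagents that add atoms: none
Why: Acid-catalysed acetal hydrolysis that discriminates the terminal, monosubstituted dioxolane from the internal trisubstituted cis-dioxolane on C1/C6, the selectivity known for 5,6- over 2,3-acetonides of mannose derivatives; the weakly acidic medium does not promote benzoyl migration from O5 to O4.

Step 5
Reactants: 7 terminal diol
Product: 8 bis(tert-butyldimethylsilyl) ether of 7 (C4–OTBS secondary, C3–OTBS primary)
Conditions: TBSOTf, 2,6-lutidine, CH2Cl2, −78 → 0 °C
Reagents that add atoms: tert-butyldimethylsilyl triflate, CC(C)(C)[Si](C)(C)OS(=O)(=O)C(F)(F)F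
Why: Silylation with the silyl triflate and a hindered pyridine base is fast at low temperature for primary and secondary hydroxyls alike and leaves no time for a base-induced O5 to O4 benzoyl shift.

Step 6
Reactants: 8 bis-silyl ether with C2 vinyl group
Product: 9 C2 methyl ketone (acetyl group on quaternary C1; C4–OTBS, C3–OTBS, C5 and C7 benzoates, C1/C6 acetonide)
Conditions: PdCl2(Quinox) (cat.; Quinox = 2-(4,5-dihydro-1,3-oxazol-2-yl)quinoline), AgSbF6 (cat.), 70% aq. t-BuOOH, CH2Cl2, 0 °C → rt
Reagents that add atoms: tert-butyl hydroperoxide, CC(C)(C)OO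
Why: Wacker-type oxidation of a monosubstituted alkene with a cationic quinoline–oxazoline complex of divalent palladium and tert-butyl hydroperoxide, a system developed for methyl ketone formation from alkenes bearing protected allylic oxygen; the ketone appears only now, when O4 and O5 are both blocked and no hemiketal can form.

Step 7
Reactants: 9 methyl ketone bis-silyl ether
Product: 10 primary alcohol (C3–OH free; C4–OTBS retained)
Conditions: HF·pyridine, pyridine, THF, 0 °C
Reagents that add atoms: none
Why: Buffered HF·pyridine removes the unhindered primary silyl ether well before the secondary one at C4 (steric discrimination in desilylation), and the acidic medium leaves the benzoates and the acetonide untouched.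

Step 8
Reactants: 10 primary alcohol
Product: 11 C3 aldehyde (α-silyloxy aldehyde; C2 methyl ketone retained)
Conditions: Dess–Martin periodinane, CH2Cl2, 0 °C → rt
Reagents that add atoms: none
Why: Dess–Martin oxidation of a primary alcohol under non-basic conditions gives the α-silyloxy aldehyde without epimerisation at C4 or β-elimination of the C5 benzoate.

Step 9
Reactants: 11 keto aldehyde
Product: 12 vinyl ketone (C3 vinyl group on C4; C2 methyl ketone, C4–OTBS, C5 and C7 benzoates, C1/C6 acetonide)
Conditions: Ph3PCH3Br, KN(SiMe3)2, THF, −78 → −20 °C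
Reagents that add atoms: methyltriphenylphosphonium bromide, C[P+](c1ccccc1)(c1ccccc1)c1ccccc1.[Br-]
Why: Wittig methylenation at low temperature is far faster at the aldehyde than at the hindered methyl ketone beside quaternary C1 or at the benzoates, and the short cold exposure to the ylide preserves the C4 configuration.

Step 10
Reactants: 12 vinyl ketone
Product: 13 acyclic diene: C2 tert-butyldimethylsilyl enol ether (C2(OTBS)=CH2), C3 vinyl, C4–OTBS, C5 and C7 benzoates, C1/C6 acetonide
Conditions: TBSOTf, Et3N, CH2Cl2, 0 °C
Reagents that add atoms: tert-butyldimethylsilyl triflate, CC(C)(C)[Si](C)(C)OS(=O)(=O)C(F)(F)F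
Why: Soft enolisation and O-silylation of a methyl ketone with silyl triflate and triethylamine; because C1 is quaternary the ketone can enolise only into the methyl group, so the 2-silyloxy-1-alkene is formed as a single regioisomer.

Step 11
Reactants: 13 acyclic silyl enol ether diene
Product: 14 cyclic C2 silyl enol ether (cyclohexene C2(OTBS)=C3; C4–OTBS, C5 and C7 benzoates, cis-fused C1/C6 acetonide)
Conditions: second-generation Grubbs catalyst RuCl2(H2IMes)(PCy3)(=CHPh) (5–10 mol %), degassed toluene (about 0.005 M), 80 °C, argon purge
Reagents that add atoms: none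
Why: The ruthenium benzylidene exchanges onto the monosubstituted C3 vinyl group, the new alkylidene adds in a [2+2] sense to the 1,1-disubstituted enol ether alkene with ruthenium on the terminal CH2, and cycloreversion gives the C2=C3 bond and a ruthenium methylidene that carries the chain with loss of ethylene. The closest known reaction is ring-closing metathesis of acyclic tert-butyldimethylsilyl enol ether dienes to cyclic silyl enol ethers with this catalyst. The carbocycle C1–C6 forms by closure of a 1,7-diene to a cyclohexene, the only ring made in the route. No stereocentre is created, and C1, C4, C5 and C6 are spectators. The step needs ring closure to win over intermolecular metathesis at the C3 vinyl group; high dilution, removal of ethylene and the cis-fused C1/C6 acetonide, which holds the C2 and C5 arms on the same face of the dioxolane, secure it. The position of the enol ether double bond was fixed in step 10 and is not at stake here.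

Step 12
Reactants: 14 cyclic silyl enol ether
Product: 15 keto alcohol acetonide (C2 ketone, C3 H2, C4–OH; C5 and C7 benzoates, C1/C6 acetonide)
Conditions: HF·pyridine, THF, 0 °C → rt
Reagents that add atoms: none
Why: Fluoride-assisted protodesilylation converts the silyl enol ether into the C2 ketone (C3 becomes CH2) and cleaves the C4 silyl ether; the mildly acidic HF·pyridine avoids the E1cB loss of the C4 oxygen and the acyl migration that a basic fluoride source could cause.

Step 13
Reactants: 15 keto alcohol acetonide
Product: 16 target, [(1S,2S,3R,4R)-3-(benzoyloxy)-1,2,4-trihydroxy-6-oxocyclohexyl]methyl benzoate (route numbering: C1 S, C4 R, C5 R, C6 S)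
Conditions: TFA/H2O (9:1), 0 °C
Reagents that add atoms: none
Why: Acid-catalysed hydrolysis of the remaining isopropylidene acetal liberates the C1 and C6 hydroxyls; short exposure at low temperature limits dehydration of the β-hydroxy ketone and benzoyl migration, and no stereocentre is touched.

**Compound list**
1 | 2,3:5,6-di-O-isopropylidene-α-D-mannofuranose | O[C@@H]1[C@H]2OC(C)(C)O[C@H]2[C@@H]([C@H]2COC(C)(C)O2)O1 | starting material
2 | formaldehyde | C=O | starting material
3 | 2-C-(hydroxymethyl)-2,3:5,6-di-O-isopropylidene-D-mannofuranose (anomeric mixture) | OC1[C@@]2(CO)OC(C)(C)O[C@H]2[C@@H]([C@H]2COC(C)(C)O2)O1 | intermediate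
4 | alkene diol: C2 vinyl, C7–OH, C5–OH, two acetonides | C=C[C@@]1(CO)OC(C)(C)O[C@H]1[C@H](O)[C@H]1COC(C)(C)O1 | intermediate
5 | benzoyl chloride | O=C(Cl)c1ccccc1 | starting material
6 | dibenzoate (C7–OBz, C5–OBz), two acetonides, C2 vinyl | C=C[C@@]1(COC(=O)c2ccccc2)OC(C)(C)O[C@H]1[C@H](OC(=O)c1ccccc1)[C@H]1COC(C)(C)O1 | intermediate
7 | terminal diol (C4–OH, C3–OH), C1/C6 acetonide, dibenzoate, C2 vinyl | C=C[C@@]1(COC(=O)c2ccccc2)OC(C)(C)O[C@H]1[C@H](OC(=O)c1ccccc1)[C@H](O)CO | intermediate
8 | bis-TBS ether (C4–OTBS, C3–OTBS), C2 vinyl | C=C[C@@]1(COC(=O)c2ccccc2)OC(C)(C)O[C@H]1[C@H](OC(=O)c1ccccc1)[C@H](O[Si](C)(C)C(C)(C)C)CO[Si](C)(C)C(C)(C)C | intermediate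
9 | C2 methyl ketone, bis-TBS ether | CC(=O)[C@@]1(COC(=O)c2ccccc2)OC(C)(C)O[C@H]1[C@H](OC(=O)c1ccccc1)[C@H](O[Si](C)(C)C(C)(C)C)CO[Si](C)(C)C(C)(C)C | intermediate
10 | C2 methyl ketone, C3 primary alcohol, C4–OTBS | CC(=O)[C@@]1(COC(=O)c2ccccc2)OC(C)(C)O[C@H]1[C@H](OC(=O)c1ccccc1)[C@H](O[Si](C)(C)C(C)(C)C)CO | intermediate
11 | C2 methyl ketone, C3 aldehyde, C4–OTBS | CC(=O)[C@@]1(COC(=O)c2ccccc2)OC(C)(C)O[C@H]1[C@H](OC(=O)c1ccccc1)[C@H](O[Si](C)(C)C(C)(C)C)C=O | intermediate
12 | C2 methyl ketone, C3 vinyl, C4–OTBS | CC(=O)[C@@]1(COC(=O)c2ccccc2)OC(C)(C)O[C@H]1[C@H](OC(=O)c1ccccc1)[C@H](O[Si](C)(C)C(C)(C)C)C=C | intermediate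
13 | acyclic diene: C2 TBS enol ether, C3 vinyl, C4–OTBS, C5/C7 benzoates, C1/C6 acetonide | C=C(O[Si](C)(C)C(C)(C)C)[C@@]1(COC(=O)c2ccccc2)OC(C)(C)O[C@H]1[C@H](OC(=O)c1ccccc1)[C@H](O[Si](C)(C)C(C)(C)C)C=C | intermediate
14 | cyclic C2 TBS enol ether, C4–OTBS, C5/C7 benzoates, C1/C6 acetonide | O=C(OC[C@]12OC(C)(C)O[C@H]1[C@H](OC(=O)c1ccccc1)[C@H](O[Si](C)(C)C(C)(C)C)C=C2O[Si](C)(C)C(C)(C)C)c1ccccc1 | intermediate
15 | keto alcohol acetonide (C2 ketone, C4–OH) | O=C(OC[C@]12OC(C)(C)O[C@H]1[C@H](OC(=O)c1ccccc1)[C@H](O)CC2=O)c1ccccc1 | intermediate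
16 | [(1S,2S,3R,4R)-3-(benzoyloxy)-1,2,4-trihydroxy-6-oxocyclohexyl]methyl benzoate (CNP0127041.1) | O=C(OC[C@@]1(O)C(=O)C[C@@H](O)[C@@H](OC(=O)c2ccccc2)[C@@H]1O)c1ccccc1 | target

**Step count**
Total: 13 steps. Longest linear sequence: 13 steps, from 1 to 16.

**Steps most likely to fail**

Step 11. Ring closure onto the 1,1-disubstituted enol ether beside quaternary C1 may be slower than intermolecular metathesis at the C3 vinyl group, and the enol ether may be lost to adventitious acid. The fallback closes the ring as an aldol bond between C3 and C4 instead. It sets out from ketone 9.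
- TBSOTf and Et3N would give the silyl enol ether F1.
- N-Bromosuccinimide in THF at 0 °C would give the bromomethyl ketone F2.
- HF·pyridine, left until both silyl ethers are gone, would give the bromo keto diol F3.
- NaIO4 in aqueous THF would cleave the diol to the C4 aldehyde F4, with loss of the former C3 carbon.
- SmI2 (two equivalents, THF, −78 °C) would form the samarium enolate only at the bromomethyl carbon, which becomes the new C3, and an intramolecular Reformatsky-type aldol addition would close the six-membered ring.

The fallback comes back to the route at keto alcohol 15. In this variant C4 is set in the cyclisation and no longer by mannose. A chelated chair is expected to place the new hydroxyl cis to the C5 benzoate, as in related aldol ring closures of sugar-derived 1,5-dicarbonyl compounds, but the configuration would have to be proven.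

Step 6. Coordination of palladium to the vinyl group on quaternary C1 may be slow, and oxygen may be delivered to the terminal carbon, giving an aldehyde. The fallback cleaves the alkene instead of oxidising it. It sets out from 8.
- Ozone in CH2Cl2/MeOH at −78 °C followed by PPh3 would give the C2 aldehyde F5, which has no α-hydrogen and can neither epimerise nor eliminate.
- MeMgBr in THF at −78 °C adds to the aldehyde faster than to the benzoates and would give the secondary alcohol F6 as a mixture of C2 epimers.
- Dess–Martin periodinane would then give ketone 9, where the route is rejoined.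

Step 2. The basic ylide may trigger retro-aldol loss of formaldehyde from the β-oxido aldehyde form of 3, or the hindered lactol may open too slowly. The fallback is a Peterson sequence in place of the Wittig reaction. It sets out from lactol 3.
- Me3SiCH2MgCl in THF would add to the aldehyde form and give the β-hydroxysilane F7, which no longer contains an aldehyde.
- KH in THF would eliminate the silanolate and give alkene diol 4, where the route is rejoined.

**Further compounds**
F1 | step 11 | TBS enol ether of ketone 9 (C2(OTBS)=CH2, C4–OTBS, C3–OTBS) | C=C(O[Si](C)(C)C(C)(C)C)[C@@]1(COC(=O)c2ccccc2)OC(C)(C)O[C@H]1[C@H](OC(=O)c1ccccc1)[C@H](O[Si](C)(C)C(C)(C)C)CO[Si](C)(C)C(C)(C)C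
F2 | step 11 | bromomethyl ketone, bis-TBS ether | BrCC(=O)[C@@]1(COC(=O)c2ccccc2)OC(C)(C)O[C@H]1[C@H](OC(=O)c1ccccc1)[C@H](O[Si](C)(C)C(C)(C)C)CO[Si](C)(C)C(C)(C)C
F3 | step 11 | bromomethyl ketone, terminal diol | BrCC(=O)[C@@]1(COC(=O)c2ccccc2)OC(C)(C)O[C@H]1[C@H](OC(=O)c1ccccc1)[C@H](O)CO
F4 | step 11 | bromomethyl ketone, C4 aldehyde | BrCC(=O)[C@@]1(COC(=O)c2ccccc2)OC(C)(C)O[C@H]1[C@H](OC(=O)c1ccccc1)C=O
F5 | step 6 | C2 aldehyde, bis-TBS ether | O=C[C@@]1(COC(=O)c2ccccc2)OC(C)(C)O[C@H]1[C@H](OC(=O)c1ccccc1)[C@H](O[Si](C)(C)C(C)(C)C)CO[Si](C)(C)C(C)(C)C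
F6 | step 6 | C2 secondary alcohol (epimer mixture), bis-TBS ether | CC(O)[C@@]1(COC(=O)c2ccccc2)OC(C)(C)O[C@H]1[C@H](OC(=O)c1ccccc1)[C@H](O[Si](C)(C)C(C)(C)C)CO[Si](C)(C)C(C)(C)C
F7 | step 2 | β-hydroxysilane triol (C2 carbinol bearing CH2SiMe3, epimer mixture) | C[Si](C)(C)CC(O)[C@@]1(CO)OC(C)(C)O[C@H]1[C@H](O)[C@H]1COC(C)(C)O1
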